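A one-step picture, substrate straight to target, does not survive the earlier runs. After 25.0 s the substrate stands at 44.3 %, 43.5 % and 45.4 % on rising reagent, while the intermediate drops from 22.8 % on Monday's to 7.5 % on Tuesday's. So we treat two steps in series and ask which one holds the pace.

| flask | substrate | reagent | free catalyst | second catalyst | remark | time |
|---|---|---|---|---|---|---|
| Monday's | 0.50 M | 0.94 M | 12 mM | 2.5 mM | run made earlier |  |
| Saturday's | 0.50 M | 1.3 M | 12 mM | 2.5 mM | run made earlier |  |
| Tuesday's | 0.50 M | 2.3 M | 12 mM | 2.5 mM | run made earlier |  |
| south | 0.50 M | 0.750 M | 12 mM | 2.5 mM |  | 2.0 min |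
| south-east | 0.50 M | 2.20 M | 12 mM | 2.5 mM |  | 2.0 min |

| run | time / s | target / % | intermediate / % | substrate / % |
|---|---|---|---|---|
| Monday's | 25.0 | 30.5 | 22.8 | 44.3 |
| Monday's | 50.0 | 54.4 | 16.7 | 29.4 |
| Monday's | 80.0 | 73.5 | 8.9 | 18.3 |
| Monday's | 90.0 | 73.3 | 6.6 | 19.4 |
| Monday's | 120 | 80.2 | 3.4 | 12.5 |
| Saturday's | 25.0 | 36.2 | 17.7 | 43.5 |
| Saturday's | 50.0 | 63.0 | 9.8 | 27.5 |
| Saturday's | 80.0 | 74.4 | 4.2 | 18.6 |
| Saturday's | 90.0 | 76.8 | 3.9 | 18.4 |
| Saturday's | 120 | 84.3 | 2.3 | 12.8 |
| Tuesday's | 25.0 | 45.3 | 7.5 | 45.4 |
| Tuesday's | 50.0 | 66.0 | 2.1 | 28.5 |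
| Tuesday's | 80.0 | 76.8 | 1.2 | 20.0 |
| Tuesday's | 90.0 | 78.4 | 3.1 | 17.4 |
| Tuesday's | 120 | 84.5 | 1.0 | 11.2 |

(readings scatter by 1 percentage point)

- which of these there is most of at the end, counted by the substrate in it, south (substrate / intermediate / target)
- which of these there is most of at the end, counted by the substrate in it, south-east (substrate / intermediate / target)
- final amount of the leader among these, as a percentage of the substrate charged, in south
- final amount of the leader among these, as a percentage of the substrate charged, in south-east

The inverse of the substrate fraction rises roughly linearly; Saturday's reading at 50.0 s gives a slope s = 0.0527 s⁻¹. Between 25.0 s and 50.0 s Saturday's target gains 27 percentage points over a mean intermediate of 13.8 %. Taking one equivalent of reagent per target, mean [reagent] is 1.05 M, so the intermediate clears at κ[reagent] with κ = 0.0741 M⁻¹ s⁻¹.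

Setting κ[reagent] equal to s gives the crossing reagent, the [reagent] at which the two steps have equal rate coefficients at the start of a flask with 12 mM of free catalyst: 0.711 M. It is a mark for the start and not a later handover of the rate-limiting step, because the first step's coefficient is s times the substrate fraction and falls as the run goes on.

South-east, even after losing one equivalent, keeps 1.70 M, more than the crossing, so we expect little intermediate there. South starts near the crossing, so its two steps begin with like coefficients and we expect its intermediate to build up.

The forecast names target in south and target in south-east, at 77 % (71 % to 81 %) and 85 % (82 % to 88 %): “South-east resembles Tuesday”.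

    substrate + free catalyst → free catalyst + intermediate (k = 3.93 M⁻¹ s⁻¹)
    reagent + second catalyst + intermediate → second catalyst + target (k = 28.5 M⁻² s⁻¹)
    substrate + free catalyst → spent catalyst (k = 0.0917 M⁻¹ s⁻¹)

South gives 77.4 % of target and south-east 84.1 %. Substrate stands at 13 % and 13 %, so the gap of 6.7 points sits in intermediate, 7.70 % against 0.945 %. As charged, south's [reagent] stands at 1.05 times the crossing and south-east's at 3.09 times. The neighbour of south-east charged with 4.80 mM of free catalyst has its crossing scaled down with that charge to 0.285 M, below its charged 2.20 M; its intermediate is 0.236 %, with substrate at 59 %.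

All runs were generated by integration for an exercise, and the scatter is random.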